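**Plan**
- Cuts, in retrosynthetic order: the five O–Si bonds; the C2–C3 bond of flavanone ring C; the diazo group; the ArCH2–aryl bond at C3' of the flavone B ring; the benzyl ether C–O bond; the flavone pyranone ring.
- Enabling feature: in ring C of the flavanone, C2 is a benzylic carbon on O1 and C3 is an aryl-bearing carbon alpha to the C4 ketone, so C2–C3 maps onto insertion of an aryl keto carbene at C3 into the O–CH2 of a 4-(silyloxy)benzyl aryl ether.
- Forward: the flavone ring system is built first by diketone cyclodehydration (steps 5–9) and the silylated A-ring ketone in parallel (steps 1–4); the halves are joined by ketone alpha-arylation (step 10); diazo transfer (step 11); flavanone ring C closes last (step 12); desilylation (step 13).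
- Stereochemistry: C2 (S) comes from the chiral dirhodium carboxylate in the insertion; C3 (R) follows by equilibration to the trans, diequatorial arrangement.

Key step: step 12

Assumption: whichever antipode of the tert-leucine-derived catalyst delivers (2S) is used in step 12.

Abbreviations: TIPS = triisopropylsilyl, TBS = tert-butyldimethylsilyl.

**Route**

Step 1
Reactants: 1 4-hydroxybenzaldehyde
Product: 2 4-(triisopropylsilyloxy)benzaldehyde
Conditions: TIPSCl, imidazole, DMF, rt
Reagents that add atoms: chlorotriisopropylsilane, CC(C)[Si](Cl)(C(C)C)C(C)C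
Why: Imidazole-promoted silylation of the phenol should proceed cleanly and leave the aldehyde untouched.

Step 2
Reactants: 2 4-(triisopropylsilyloxy)benzaldehyde
Product: 3 [4-(triisopropylsilyloxy)phenyl]methanol
Conditions: NaBH4, MeOH/THF, 0 °C
Reagents that add atoms: none
Why: Borohydride reduction of the aldehyde to the benzylic alcohol should be fast at 0 °C, and the hindered aryl silyl ether should survive the brief protic conditions.

Step 3
Reactants: 4 2',4',6'-trihydroxyacetophenone (dried)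
Product: 5 1-[2-hydroxy-4,6-bis(triisopropylsilyloxy)phenyl]ethanone
Conditions: TIPSCl (2.1 equiv), imidazole, DMF, 0 °C to rt
Reagents that add atoms: chlorotriisopropylsilane, CC(C)[Si](Cl)(C(C)C)C(C)C
Why: Selective silylation should take the para hydroxyl and one ortho hydroxyl, because the last ortho hydroxyl is locked in a hydrogen bond to the acetyl carbonyl and resists the bulky chloride, as in the usual bis-protection of phloroacetophenone.

Step 4
Reactants: 5 1-[2-hydroxy-4,6-bis(triisopropylsilyloxy)phenyl]ethanone; 3 [4-(triisopropylsilyloxy)phenyl]methanol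
Product: 6 1-[2-{[4-(triisopropylsilyloxy)phenyl]methoxy}-4,6-bis(triisopropylsilyloxy)phenyl]ethanone
Conditions: PPh3, DIAD, THF, 0 °C to rt
Reagents that add atoms: none
Why: Mitsunobu etherification of the acidic chelated phenol with a primary benzylic alcohol is neutral, so the aryl silyl ethers should not migrate or cleave.

Step 5
Reactants: 7 3-bromo-4-hydroxybenzoic acid
Product: 8 tert-butyldimethylsilyl 3-bromo-4-(tert-butyldimethylsilyloxy)benzoate
Conditions: TBSCl (2.2 equiv), imidazole, DMF, rt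
Reagents that add atoms: tert-butylchlorodimethylsilane, CC(C)(C)[Si](C)(C)Cl
Why: Imidazole-promoted silylation should convert both the phenol and the carboxylic acid, giving a silyl ester that is a direct precursor of the acid chloride.

Step 6
Reactants: 8 tert-butyldimethylsilyl 3-bromo-4-(tert-butyldimethylsilyloxy)benzoate
Product: 9 3-bromo-4-(tert-butyldimethylsilyloxy)benzoyl chloride
Conditions: (COCl)2, DMF (cat.), CH2Cl2, 0 °C to rt
Reagents that add atoms: oxalyl chloride, ClC(=O)C(=O)Cl
Why: The Vilsmeier-type reagent from oxalyl chloride and DMF should turn the silyl ester into the acid chloride under neutral conditions that keep the aryl silyl ether.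

Step 7
Reactants: 10 2',6'-dihydroxy-4'-methoxyacetophenone; 9 3-bromo-4-(tert-butyldimethylsilyloxy)benzoyl chloride
Product: 11 1-[3-bromo-4-(tert-butyldimethylsilyloxy)phenyl]-3-(2,6-dihydroxy-4-methoxyphenyl)propane-1,3-dione
Conditions: LiN(SiMe3)2 (4.2 equiv), THF, –78 to –10 °C; then 9, –78 °C to rt; aq. HCl work-up
Reagents that add atoms: none
Why: The lithium polyanion (two phenoxides and the enolate) should be acylated at the enolate carbon by the aroyl chloride, a Claisen-type C-acylation that gives the beta-diketone without protecting the ring hydroxyls.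

Step 8
Reactants: 11 1-[3-bromo-4-(tert-butyldimethylsilyloxy)phenyl]-3-(2,6-dihydroxy-4-methoxyphenyl)propane-1,3-dione
Product: 12 2-(3-bromo-4-hydroxyphenyl)-5-hydroxy-7-methoxy-4H-chromen-4-one
Conditions: AcOH, H2SO4 (cat.), 95 °C
Reagents that add atoms: none
Why: Acid-catalysed cyclodehydration of the ortho-hydroxyaryl beta-diketone should close the flavone pyranone ring (either of the two equivalent hydroxyls gives the same product), and the hot acid should also cleave the aryl silyl ether.

Step 9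
Reactants: 12 2-(3-bromo-4-hydroxyphenyl)-5-hydroxy-7-methoxy-4H-chromen-4-one
Product: 13 2-[3-bromo-4-(triisopropylsilyloxy)phenyl]-7-methoxy-5-(triisopropylsilyloxy)-4H-chromen-4-one
Conditions: TIPSOTf (3 equiv), 2,6-lutidine, CH2Cl2, 0 °C to rt
Reagents that add atoms: triisopropylsilyl trifluoromethanesulfonate, CC(C)[Si](OS(=O)(=O)C(F)(F)F)(C(C)C)C(C)C
Why: The silyl triflate is electrophilic enough to silylate the chelated 5-hydroxyl as well as the 4'-hydroxyl, and the flavone has no enolisable position that could compete.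

Step 10
Reactants: 6 1-[2-{[4-(triisopropylsilyloxy)phenyl]methoxy}-4,6-bis(triisopropylsilyloxy)phenyl]ethanone; 13 2-[3-bromo-4-(triisopropylsilyloxy)phenyl]-7-methoxy-5-(triisopropylsilyloxy)-4H-chromen-4-one
Product: 14 2-[5-(7-methoxy-4-oxo-5-(triisopropylsilyloxy)-4H-chromen-2-yl)-2-(triisopropylsilyloxy)phenyl]-1-[2-{[4-(triisopropylsilyloxy)phenyl]methoxy}-4,6-bis(triisopropylsilyloxy)phenyl]ethanone
Conditions: Pd2(dba)3 (zerovalent palladium, 2.5 mol %), XPhos, K3PO4, toluene, 90 °C; 6 in slight excess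
Reagents that add atoms: none
Why: Palladium-catalysed alpha-arylation of the methyl ketone with the aryl bromide should give the deoxybenzoin, with the mild phosphate base and the robust TIPS ethers chosen to avoid desilylation, and the more acidic product enolate disfavouring a second arylation.

Step 11
Reactants: 14 the deoxybenzoin from step 10
Product: 15 2-diazo-2-[5-(7-methoxy-4-oxo-5-(triisopropylsilyloxy)-4H-chromen-2-yl)-2-(triisopropylsilyloxy)phenyl]-1-[2-{[4-(triisopropylsilyloxy)phenyl]methoxy}-4,6-bis(triisopropylsilyloxy)phenyl]ethanone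
Conditions: 4-acetamidobenzenesulfonyl azide, DBU, MeCN/CH2Cl2, 0 °C to rt
Reagents that add atoms: 4-acetamidobenzenesulfonyl azide, CC(=O)Nc1ccc(S(=O)(=O)N=[N+]=[N-])cc1
Why: Regitz diazo transfer to the doubly activated benzylic methylene of a benzyl aryl ketone is standard with a sulfonyl azide and DBU, and anhydrous conditions should spare the silyl ethers.

Step 12
Reactants: 15 the alpha-diazo deoxybenzoin from step 11
Product: 17 (2S,3R)-3-[5-(7-methoxy-4-oxo-5-(triisopropylsilyloxy)-4H-chromen-2-yl)-2-(triisopropylsilyloxy)phenyl]-5,7-bis(triisopropylsilyloxy)-2-[4-(triisopropylsilyloxy)phenyl]chroman-4-one, via cis-(2S,3S) pentasilyl flavanone 16 (not isolated)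
Conditions: Rh2(PTTL)4 [dirhodium tetrakis(N-phthaloyl-tert-leucinate), divalent rhodium] (2 mol %) in the antipode that leads to the 2S series, toluene, 0 °C to rt; then Et3N, rt
Reagents that add atoms: none
Why: The dirhodium catalyst should expel N2 from 15 to give an aryl/acyl (donor–acceptor) rhodium carbene at the future C3, which inserts through a concerted three-centre, hydride-transfer-like transition state into a C–H bond of the neighbouring ArCH2–O group and so forms C2–C3. The closest known reaction type is the dirhodium-catalysed intramolecular C–H insertion of aryl diazo ketones and aryldiazoacetates into ether-activated benzylic C–H bonds, which gives chromanones and 2-aryl-2,3-dihydrobenzofurans. Ring C closes as a six-membered ring by a formal 1,6-insertion (C3, C4, C4a, C8a, O1, C2) at the only activated C–H within reach of the carbene. C2 is set by the chiral carboxylate ligands, which should select the pro-S benzylic hydrogen and replace it with retention, while C3 is expected to emerge cis and is then brought to the trans, diequatorial (3R) arrangement by triethylamine-mediated enolisation that does not touch C2. The step needs C–H insertion to win over oxonium ylide formation with Stevens-type benzyl shift, Wolff rearrangement and attack on the silyl ethers; this should be secured by the weakly basic oxygen of the acyl-substituted aryl ether, the bulky TIPS ethers that offer no activated C–H, the para silyloxy group that makes the benzylic C–H hydridic, and the selective donor–acceptor carbene.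

Step 13
Reactants: 17 the trans pentasilyl flavanone from step 12
Product: 18 (2S,3R)-5,7-dihydroxy-3-[2-hydroxy-5-(5-hydroxy-7-methoxy-4-oxo-4H-chromen-2-yl)phenyl]-2-(4-hydroxyphenyl)chroman-4-one
Conditions: HF·pyridine, pyridine, THF, 0 °C to rt
Reagents that add atoms: none
Why: Fluoride cleavage of the five aryl silyl ethers in a buffered, weakly acidic medium should avoid enolate formation and base-induced opening of ring C, so C2 is kept and C3 stays in the thermodynamically preferred trans arrangement; the methyl ether is inert.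

**Compound list**

1 | 4-hydroxybenzaldehyde | O=Cc1ccc(O)cc1 | starting material
2 | 4-(triisopropylsilyloxy)benzaldehyde | O=Cc1ccc(O[Si](C(C)C)(C(C)C)C(C)C)cc1 | intermediate
3 | [4-(triisopropylsilyloxy)phenyl]methanol | OCc1ccc(O[Si](C(C)C)(C(C)C)C(C)C)cc1 | intermediate
4 | 2',4',6'-trihydroxyacetophenone | CC(=O)c1c(O)cc(O)cc1O | starting material
5 | 1-[2-hydroxy-4,6-bis(triisopropylsilyloxy)phenyl]ethanone | CC(=O)c1c(O)cc(O[Si](C(C)C)(C(C)C)C(C)C)cc1O[Si](C(C)C)(C(C)C)C(C)C | intermediate
6 | 1-[2-{[4-(triisopropylsilyloxy)phenyl]methoxy}-4,6-bis(triisopropylsilyloxy)phenyl]ethanone | CC(=O)c1c(OCc2ccc(O[Si](C(C)C)(C(C)C)C(C)C)cc2)cc(O[Si](C(C)C)(C(C)C)C(C)C)cc1O[Si](C(C)C)(C(C)C)C(C)C | intermediate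
7 | 3-bromo-4-hydroxybenzoic acid | OC(=O)c1ccc(O)c(Br)c1 | starting material
8 | tert-butyldimethylsilyl 3-bromo-4-(tert-butyldimethylsilyloxy)benzoate | CC(C)(C)[Si](C)(C)OC(=O)c1ccc(O[Si](C)(C)C(C)(C)C)c(Br)c1 | intermediate
9 | 3-bromo-4-(tert-butyldimethylsilyloxy)benzoyl chloride | O=C(Cl)c1ccc(O[Si](C)(C)C(C)(C)C)c(Br)c1 | intermediate
10 | 2',6'-dihydroxy-4'-methoxyacetophenone | CC(=O)c1c(O)cc(OC)cc1O | starting material
11 | 1-[3-bromo-4-(tert-butyldimethylsilyloxy)phenyl]-3-(2,6-dihydroxy-4-methoxyphenyl)propane-1,3-dione | COc1cc(O)c(C(=O)CC(=O)c2ccc(O[Si](C)(C)C(C)(C)C)c(Br)c2)c(O)c1 | intermediate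
12 | 2-(3-bromo-4-hydroxyphenyl)-5-hydroxy-7-methoxy-4H-chromen-4-one | COc1cc(O)c2c(=O)cc(-c3ccc(O)c(Br)c3)oc2c1 | intermediate
13 | 2-[3-bromo-4-(triisopropylsilyloxy)phenyl]-7-methoxy-5-(triisopropylsilyloxy)-4H-chromen-4-one | COc1cc(O[Si](C(C)C)(C(C)C)C(C)C)c2c(=O)cc(-c3ccc(O[Si](C(C)C)(C(C)C)C(C)C)c(Br)c3)oc2c1 | intermediate
14 | 2-[5-(7-methoxy-4-oxo-5-(triisopropylsilyloxy)-4H-chromen-2-yl)-2-(triisopropylsilyloxy)phenyl]-1-[2-{[4-(triisopropylsilyloxy)phenyl]methoxy}-4,6-bis(triisopropylsilyloxy)phenyl]ethanone | COc1cc(O[Si](C(C)C)(C(C)C)C(C)C)c2c(=O)cc(-c3ccc(O[Si](C(C)C)(C(C)C)C(C)C)c(CC(=O)c4c(OCc5ccc(O[Si](C(C)C)(C(C)C)C(C)C)cc5)cc(O[Si](C(C)C)(C(C)C)C(C)C)cc4O[Si](C(C)C)(C(C)C)C(C)C)c3)oc2c1 | intermediate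
15 | 2-diazo-2-[5-(7-methoxy-4-oxo-5-(triisopropylsilyloxy)-4H-chromen-2-yl)-2-(triisopropylsilyloxy)phenyl]-1-[2-{[4-(triisopropylsilyloxy)phenyl]methoxy}-4,6-bis(triisopropylsilyloxy)phenyl]ethanone | COc1cc(O[Si](C(C)C)(C(C)C)C(C)C)c2c(=O)cc(-c3ccc(O[Si](C(C)C)(C(C)C)C(C)C)c(C(=[N+]=[N-])C(=O)c4c(OCc5ccc(O[Si](C(C)C)(C(C)C)C(C)C)cc5)cc(O[Si](C(C)C)(C(C)C)C(C)C)cc4O[Si](C(C)C)(C(C)C)C(C)C)c3)oc2c1 | intermediate
16 | (2S,3S)-3-[5-(7-methoxy-4-oxo-5-(triisopropylsilyloxy)-4H-chromen-2-yl)-2-(triisopropylsilyloxy)phenyl]-5,7-bis(triisopropylsilyloxy)-2-[4-(triisopropylsilyloxy)phenyl]chroman-4-one (cis) | COc1cc(O[Si](C(C)C)(C(C)C)C(C)C)c2c(=O)cc(-c3ccc(O[Si](C(C)C)(C(C)C)C(C)C)c([C@@H]4C(=O)c5c(O[Si](C(C)C)(C(C)C)C(C)C)cc(O[Si](C(C)C)(C(C)C)C(C)C)cc5O[C@@H]4c4ccc(O[Si](C(C)C)(C(C)C)C(C)C)cc4)c3)oc2c1 | intermediate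
17 | (2S,3R)-3-[5-(7-methoxy-4-oxo-5-(triisopropylsilyloxy)-4H-chromen-2-yl)-2-(triisopropylsilyloxy)phenyl]-5,7-bis(triisopropylsilyloxy)-2-[4-(triisopropylsilyloxy)phenyl]chroman-4-one (trans) | COc1cc(O[Si](C(C)C)(C(C)C)C(C)C)c2c(=O)cc(-c3ccc(O[Si](C(C)C)(C(C)C)C(C)C)c([C@H]4C(=O)c5c(O[Si](C(C)C)(C(C)C)C(C)C)cc(O[Si](C(C)C)(C(C)C)C(C)C)cc5O[C@@H]4c4ccc(O[Si](C(C)C)(C(C)C)C(C)C)cc4)c3)oc2c1 | intermediate
18 | (2S,3R)-5,7-dihydroxy-3-[2-hydroxy-5-(5-hydroxy-7-methoxy-4-oxo-4H-chromen-2-yl)phenyl]-2-(4-hydroxyphenyl)chroman-4-one | COc1cc(O)c2c(=O)cc(-c3ccc(O)c([C@H]4C(=O)c5c(O)cc(O)cc5O[C@@H]4c4ccc(O)cc4)c3)oc2c1 | target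

**Step count**

Total: 13 steps. Longest linear sequence: 9 steps (steps 5–13, from 3-bromo-4-hydroxybenzoic acid).

**Steps most likely to fail**

1. Step 12. The carbene may be captured by the ether oxygen (oxonium ylide, then benzyl shift) or undergo Wolff rearrangement instead of inserting, or the catalyst may discriminate poorly between the two enantiotopic benzylic hydrogens. The fallback sets out from 14 and comes back at 17. Hydrogenolysis of the benzyl aryl ether (H2, Pd/C (palladium on carbon), EtOAc) should give the phenolic deoxybenzoin 1-[2-hydroxy-4,6-bis(triisopropylsilyloxy)phenyl]-2-[5-(7-methoxy-4-oxo-5-(triisopropylsilyloxy)-4H-chromen-2-yl)-2-(triisopropylsilyloxy)phenyl]ethanone F1. Condensation of it with aldehyde 2 (piperidine, EtOH, reflux; Knoevenagel condensation followed by oxa-Michael closure, the classical 2,3-diarylchromanone synthesis) should give the trans flavanone as a racemate, that is 17 together with its (2R,3S) enantiomer F2. Preparative chromatography on a chiral stationary phase would then deliver 17.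

2. Step 10. Silyl transfer from the aryl silyl ethers to the potassium enolate, slow coupling at the two hindered centres or a second arylation may erode the union. The fallback sets out from 6 and comes back at 14. Enol silylation (TMSOTf, Et3N, CH2Cl2, 0 °C) should give the trimethylsilyl enol ether of ketone 6 F3. Its base-free coupling with bromide 13 through the tributyltin enolate (PdCl2[P(o-tol)3]2, divalent palladium, Bu3SnF, toluene, reflux) is a known arylation of methyl ketone silyl enol ethers and should give 14.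

3. Step 11. Deprotonation of the hindered, poorly conjugated ketone may be incomplete, or DBU may start to remove silyl groups before diazo transfer is complete. The fallback sets out from 14 and comes back at 15. Riley oxidation (SeO2, dioxane, reflux) should give the 1,2-diketone F4. Tosylhydrazide (TsNHNH2, EtOH, rt) should condense at the less hindered carbonyl, the one next to the flavone-bearing ring, to give the monotosylhydrazone F5. Bamford–Stevens elimination (Et3N, CH2Cl2, rt) should then give diazo ketone 15.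

**Further compounds**

F1 | step 12 | 1-[2-hydroxy-4,6-bis(triisopropylsilyloxy)phenyl]-2-[5-(7-methoxy-4-oxo-5-(triisopropylsilyloxy)-4H-chromen-2-yl)-2-(triisopropylsilyloxy)phenyl]ethanone | COc1cc(O[Si](C(C)C)(C(C)C)C(C)C)c2c(=O)cc(-c3ccc(O[Si](C(C)C)(C(C)C)C(C)C)c(CC(=O)c4c(O)cc(O[Si](C(C)C)(C(C)C)C(C)C)cc4O[Si](C(C)C)(C(C)C)C(C)C)c3)oc2c1
F2 | step 12 | (2R,3S)-3-[5-(7-methoxy-4-oxo-5-(triisopropylsilyloxy)-4H-chromen-2-yl)-2-(triisopropylsilyloxy)phenyl]-5,7-bis(triisopropylsilyloxy)-2-[4-(triisopropylsilyloxy)phenyl]chroman-4-one | COc1cc(O[Si](C(C)C)(C(C)C)C(C)C)c2c(=O)cc(-c3ccc(O[Si](C(C)C)(C(C)C)C(C)C)c([C@@H]4C(=O)c5c(O[Si](C(C)C)(C(C)C)C(C)C)cc(O[Si](C(C)C)(C(C)C)C(C)C)cc5O[C@H]4c4ccc(O[Si](C(C)C)(C(C)C)C(C)C)cc4)c3)oc2c1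
F3 | step 10 | trimethyl({1-[2-{[4-(triisopropylsilyloxy)phenyl]methoxy}-4,6-bis(triisopropylsilyloxy)phenyl]ethenyl}oxy)silane | C=C(O[Si](C)(C)C)c1c(OCc2ccc(O[Si](C(C)C)(C(C)C)C(C)C)cc2)cc(O[Si](C(C)C)(C(C)C)C(C)C)cc1O[Si](C(C)C)(C(C)C)C(C)C
F4 | step 11 | 1-[5-(7-methoxy-4-oxo-5-(triisopropylsilyloxy)-4H-chromen-2-yl)-2-(triisopropylsilyloxy)phenyl]-2-[2-{[4-(triisopropylsilyloxy)phenyl]methoxy}-4,6-bis(triisopropylsilyloxy)phenyl]ethane-1,2-dione | COc1cc(O[Si](C(C)C)(C(C)C)C(C)C)c2c(=O)cc(-c3ccc(O[Si](C(C)C)(C(C)C)C(C)C)c(C(=O)C(=O)c4c(OCc5ccc(O[Si](C(C)C)(C(C)C)C(C)C)cc5)cc(O[Si](C(C)C)(C(C)C)C(C)C)cc4O[Si](C(C)C)(C(C)C)C(C)C)c3)oc2c1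
F5 | step 11 | monotosylhydrazone of F4 at the carbonyl next to the flavone-bearing ring | COc1cc(O[Si](C(C)C)(C(C)C)C(C)C)c2c(=O)cc(-c3ccc(O[Si](C(C)C)(C(C)C)C(C)C)c(C(=NNS(=O)(=O)c6ccc(C)cc6)C(=O)c4c(OCc5ccc(O[Si](C(C)C)(C(C)C)C(C)C)cc5)cc(O[Si](C(C)C)(C(C)C)C(C)C)cc4O[Si](C(C)C)(C(C)C)C(C)C)c3)oc2c1
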